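The tetrasubstituted C8=C9 alkene of ring B (labdane numbering) is read as a Diels–Alder retron: diene C7=C8–C9=C10 and dienophile C5=C6, joined by the C1–C4 tether, give rings A and B at once by forming C5–C10 and C6–C7. The precursor is an acyclic triene whose diene is stereochemically blank (a 2,3-dialkyl-4-methylpenta-1,3-diene). On heating, a suprafacial 1,5-hydrogen shift writes the required C9=C10 geometry in situ, and a removable phenylsulfonyl group on C6 activates the dienophile. The quaternary stereocentre C4, set by catalytic desymmetrisation of a malonate, relays absolute configuration to C5 and C10.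

Key step: step 11

Remark: labdane atom numbers (C1–C20; ring A = C1–C5 and C10, ring B = C5–C10) are used for all intermediates; the antipode of the zinc ligand in step 2 is the one that delivers (S)-6; (E)-3-methylpent-2-en-4-yn-1-ol is taken as a commercial single isomer.

Step 1
Reactants: 1 dimethyl 2-methylmalonate; 2 allyl bromide
Product: 4 dimethyl 2-methyl-2-(prop-2-en-1-yl)malonate, via sodium enolate 3 (not isolated)
Conditions: NaH, THF, 0 °C; then 2, 0 °C to rt
Reagents that add atoms: none
Why: Deprotonation gives the stabilised malonate enolate, whose SN2 C-allylation (malonic ester alkylation) installs the three carbons that become C3, C2 and C1; no stereocentre arises because the two ester groups are still equivalent.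

Step 2
Reactants: 4 dimethyl 2-methyl-2-(prop-2-en-1-yl)malonate
Product: 6 methyl (S)-2-(hydroxymethyl)-2-methylpent-4-enoate, via trimethoxysilyl ether 5 (not isolated)
Conditions: ZnEt2 (10 mol%), chiral tetradentate pipecolinol-derived aminophenol ligand (5 mol%), HSi(OMe)3 (2.5 equiv), THF, 0 °C to rt; then MeOH, K2CO3 (cat.), 0 °C
Reagents that add atoms: none
Why: A chiral dinuclear zinc hydride catalyst reduces only one of the two enantiotopic ester groups by hydrosilylation (desymmetrising partial reduction of a 2,2-disubstituted malonic ester) and stops at the silyl ether, so the quaternary stereocentre C4 is set by catalyst control.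

Step 3
Reactants: 6 methyl (S)-2-(hydroxymethyl)-2-methylpent-4-enoate
Product: 7 methyl (S)-2-formyl-2-methylpent-4-enoate
Conditions: Dess–Martin periodinane, NaHCO3, CH2Cl2, 0 °C to rt
Reagents that add atoms: none
Why: Dess–Martin oxidation of the neopentyl-type primary alcohol gives an aldehyde (C5) that has no α-hydrogen and therefore cannot epimerise.

Step 4
Reactants: 7 methyl (S)-2-formyl-2-methylpent-4-enoate
Product: 8 methyl (2S,3E)-2-methyl-4-(phenylsulfonyl)-2-(prop-2-en-1-yl)but-3-enoate
Conditions: diethyl (phenylsulfonyl)methylphosphonate, NaH, THF, 0 °C to rt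
Reagents that add atoms: diethyl (phenylsulfonyl)methylphosphonate, CCOP(=O)(CS(=O)(=O)c1ccccc1)OCC
Why: Horner–Wadsworth–Emmons olefination with the sulfonyl-stabilised phosphonate carbanion should give the (E)-vinyl sulfone C5=C6 and leaves the quaternary centre untouched.

Step 5
Reactants: 9 mesityl oxide (4-methylpent-3-en-2-one)
Product: 11 3-bromo-4-methylpent-3-en-2-one, via dibromo ketone 10 (not isolated)
Conditions: Br2, CH2Cl2, 0 °C; then Et3N, 0 °C to rt
Reagents that add atoms: bromine, BrBr
Why: Bromine adds across the enone double bond and triethylamine then removes the acidic α-hydrogen together with the tertiary β-bromide (addition–elimination), returning the conjugated enone with bromine on the α-carbon (future C9).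

Step 6
Reactants: 12 (E)-3-methylpent-2-en-4-yn-1-ol
Product: 13 tert-butyldimethyl{[(2E)-3-methylpent-2-en-4-yn-1-yl]oxy}silane
Conditions: TBSCl, imidazole, DMF, 0 °C to rt
Reagents that add atoms: tert-butyldimethylsilyl chloride, CC(C)(C)[Si](C)(C)Cl
Why: Imidazole-promoted silylation protects the primary allylic alcohol (future C15–O) for the organometallic steps.

Step 7
Reactants: 13 tert-butyldimethyl{[(2E)-3-methylpent-2-en-4-yn-1-yl]oxy}silane
Product: 14 tert-butyldimethyl{[(2E)-3-methylpenta-2,4-dien-1-yl]oxy}silane
Conditions: H2 (1 atm), Pd/CaCO3 poisoned with Pb(OAc)2, quinoline, hexane, rt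
Reagents that add atoms: none
Why: Lindlar semi-hydrogenation reduces the terminal alkyne of the conjugated enyne to a vinyl group and leaves the trisubstituted (E)-alkene C13=C14 unchanged.

Step 8
Reactants: 14 tert-butyldimethyl{[(2E)-3-methylpenta-2,4-dien-1-yl]oxy}silane; 11 3-bromo-4-methylpent-3-en-2-one
Product: 16 3-{(3E)-5-[(tert-butyldimethylsilyl)oxy]-3-methylpent-3-en-1-yl}-4-methylpent-3-en-2-one, via alkylborane 15 (not isolated)
Conditions: 9-BBN, THF, 0 °C to rt; then 11, PdCl2(dppf) (5 mol%), AsPh3, K3PO4 (3 M aq), DMF, rt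
Reagents that add atoms: none
Why: 9-BBN hydroborates only the terminal vinyl group in the anti-Markovnikov sense, and B-alkyl Suzuki–Miyaura coupling of the primary borane with the α-bromo enone forms C9–C11; the new tetrasubstituted alkene carries two identical methyl groups, so no geometry has to be controlled.

Step 9
Reactants: 16 3-{(3E)-5-[(tert-butyldimethylsilyl)oxy]-3-methylpent-3-en-1-yl}-4-methylpent-3-en-2-one
Product: 18 3-{(3E)-5-[(tert-butyldimethylsilyl)oxy]-3-methylpent-3-en-1-yl}-4-methylpenta-1,3-dien-2-yl trifluoromethanesulfonate, via potassium enolate 17 (not isolated)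
Conditions: KN(SiMe3)2, THF, −78 °C; then PhNTf2, −78 to 0 °C
Reagents that add atoms: N-phenylbis(trifluoromethanesulfonimide), O=S(=O)(N(c1ccccc1)S(=O)(=O)C(F)(F)F)C(F)(F)F
Why: At −78 °C the amide base removes a proton from the acetyl methyl group (kinetic cross-conjugated enolate) rather than from the γ-methyl groups, and O-sulfonylation gives the dien-2-yl triflate in which the former carbonyl carbon is C10 and its methyl group the methylene C20.

Step 10
Reactants: 8 methyl (2S,3E)-2-methyl-4-(phenylsulfonyl)-2-(prop-2-en-1-yl)but-3-enoate; 18 dienyl triflate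
Product: 20 methyl (2S,3E)-2-methyl-2-{6-methyl-4-methylidene-5-[(3E)-5-(tert-butyldimethylsilyloxy)-3-methylpent-3-en-1-yl]hept-5-en-1-yl}-4-(phenylsulfonyl)but-3-enoate, via alkylborane 19 (not isolated)
Conditions: 9-BBN, THF, 0 °C to rt; then 18, PdCl2(dppf) (5 mol%), AsPh3, K3PO4 (3 M aq), DMF, rt, O2 excluded
Reagents that add atoms: none
Why: 9-BBN should hydroborate the unhindered terminal allyl alkene much faster than the electron-poor vinyl sulfone flanked by a quaternary carbon, and B-alkyl Suzuki–Miyaura coupling of the primary borane with the dienyl triflate forms C1–C10 without touching C4.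

Step 11
Reactants: 20 triene sulfone (C20H2=C10 and C9=C8Me2 diene)
Product: 22 methyl (4S,5R,6S,10S,13E)-15-[(tert-butyldimethylsilyl)oxy]-6-(phenylsulfonyl)labda-8,13-dien-19-oate, via hydrogen-shifted triene 21 (not isolated)
Conditions: 1,2-dichlorobenzene (degassed, 0.01 M), BHT (cat.), 195 °C, sealed tube
Reagents that add atoms: none
Why: In the s-cis conformer of the diene of 20 a hydrogen of the isopropylidene methyl group that is cis to C10 migrates suprafacially to the terminal methylene C20 through a six-membered transition state (thermal [1,5]-sigmatropic shift), which necessarily leaves the new C20 methyl cis to C8 and the tether carbon C1 trans to it in 21; this diene then adds across the vinyl sulfone C5=C6 in a concerted, asynchronous [4+2] cycloaddition that forms C5–C10 and C6–C7. The closest known reactions are the 1,5-hydrogen shift of cis-alkyl-1,3-dienes such as 2,4-dimethylpenta-1,3-diene and the intramolecular Diels–Alder reaction of 1,3,9-decatrienes that carry a terminal vinyl sulfone dienophile. Ring B is closed by the cycloaddition itself and ring A by the same C5–C10 bond through the four-carbon tether C1–C4, which adopts a chair-like six-membered array in the transition state. C10 and C5 are set together: the tether-out, methyl-in diene geometry written by the hydrogen shift, combined with a sulfonyl-endo, tether-exo transition state, should give the trans ring fusion; the (E)-dienophile places the sulfonyl group 6α (of no consequence later); and the stereocentre C4 selects the dienophile face by keeping its smaller ester group, not its methyl group, axial and syn to the incoming C20 methyl. The step needs the type 1 mode from 21 to outrun a bridged type 2 addition of 20, trans over cis fusion, and this facial bias: the hydrogen shift is reversible and nearly thermoneutral so 20 is funnelled through 21, the type 2 mode would have to bond the dimethyl-substituted terminus and create a bridgehead alkene, and the C9 side chain together with the quaternary C4 should disfavour the tether-endo (cis) array.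

Step 12
Reactants: 22 cycloadduct sulfone
Product: 23 methyl (4S,5R,10S,13E)-15-[(tert-butyldimethylsilyl)oxy]labda-8,13-dien-19-oate
Conditions: 6% Na/Hg, Na2HPO4, MeOH–THF, −20 °C to rt
Reagents that add atoms: none
Why: Sodium amalgam transfers electrons to the phenyl sulfone, the C6–S bond fragments and the carbanion is protonated by methanol (reductive desulfonylation), which leaves C6 as a methylene while the hindered ester, the silyl ether and the unconjugated alkenes are inert.

Step 13
Reactants: 23 methyl ester
Product: 24 (4S,5R,10S,13E)-15-[(tert-butyldimethylsilyl)oxy]labda-8,13-dien-19-oic acid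
Conditions: n-PrSLi (from n-PrSH, n-BuLi), HMPA, rt; then cold 0.5 M HCl to pH 3
Reagents that add atoms: none
Why: The thiolate attacks the O-methyl carbon in an SN2 dealkylation, which bypasses the hindered axial neopentyl carbonyl that resists saponification, and no stereocentre is involved.

Step 14
Reactants: 24 silyl ether acid
Product: 25 (4S,5R,10S,13E)-15-hydroxylabda-8,13-dien-19-oic acid
Conditions: Bu4NF, THF, rt; aq NH4Cl work-up
Reagents that add atoms: none
Why: Fluoride cleaves the Si–O bond of the primary silyl ether under conditions that leave the acid (as its carboxylate) and both alkenes unchanged.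

Step 15
Reactants: 25 hydroxy acid
Product: 26 (4S,5R,10S,13E)-15-acetoxylabda-8,13-dien-19-oic acid
Conditions: Ac2O (1.2 equiv), pyridine, DMAP (cat.), CH2Cl2, 0 °C; aqueous work-up
Reagents that add atoms: acetic anhydride, CC(=O)OC(C)=O
Why: The unhindered primary allylic alcohol is acetylated under nucleophilic catalysis far faster than the hindered tertiary axial carboxylic acid can be activated, so the free acid should be retained.

Compound list
1 | dimethyl 2-methylmalonate | COC(=O)C(C)C(=O)OC | starting material
2 | allyl bromide (3-bromoprop-1-ene) | C=CCBr | starting material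
3 | sodium enolate of dimethyl 2-methylmalonate (not isolated) | [Na+].COC(=O)[C-](C)C(=O)OC | intermediate
4 | dimethyl 2-methyl-2-(prop-2-en-1-yl)malonate | COC(=O)C(C)(CC=C)C(=O)OC | intermediate
5 | methyl (S)-2-methyl-2-{[(trimethoxysilyl)oxy]methyl}pent-4-enoate (not isolated) | CO[Si](OC)(OC)OC[C@@](C)(C(=O)OC)CC=C | intermediate
6 | methyl (S)-2-(hydroxymethyl)-2-methylpent-4-enoate | OC[C@@](C)(C(=O)OC)CC=C | intermediate
7 | methyl (S)-2-formyl-2-methylpent-4-enoate | O=C[C@@](C)(C(=O)OC)CC=C | intermediate
8 | methyl (2S,3E)-2-methyl-4-(phenylsulfonyl)-2-(prop-2-en-1-yl)but-3-enoate | O=S(=O)(c1ccccc1)/C=C/[C@@](C)(C(=O)OC)CC=C | intermediate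
9 | mesityl oxide (4-methylpent-3-en-2-one) | CC(=O)C=C(C)C | starting material
10 | 3,4-dibromo-4-methylpentan-2-one (not isolated) | CC(=O)C(Br)C(C)(C)Br | intermediate
11 | 3-bromo-4-methylpent-3-en-2-one | CC(=O)C(Br)=C(C)C | intermediate
12 | (E)-3-methylpent-2-en-4-yn-1-ol | C#C/C(C)=C/CO | starting material
13 | tert-butyldimethyl{[(2E)-3-methylpent-2-en-4-yn-1-yl]oxy}silane | C#C/C(C)=C/CO[Si](C)(C)C(C)(C)C | intermediate
14 | tert-butyldimethyl{[(2E)-3-methylpenta-2,4-dien-1-yl]oxy}silane | C=C/C(C)=C/CO[Si](C)(C)C(C)(C)C | intermediate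
15 | 9-{(3E)-5-[(tert-butyldimethylsilyl)oxy]-3-methylpent-3-en-1-yl}-9-borabicyclo[3.3.1]nonane (not isolated) | CC(C)(C)[Si](C)(C)OC/C=C(\C)CCB1C2CCCC1CCC2 | intermediate
16 | 3-{(3E)-5-[(tert-butyldimethylsilyl)oxy]-3-methylpent-3-en-1-yl}-4-methylpent-3-en-2-one | CC(=O)C(CC/C(C)=C/CO[Si](C)(C)C(C)(C)C)=C(C)C | intermediate
17 | potassium enolate of 16 at the acetyl methyl group (not isolated) | [K+].[O-]C(=C)C(CC/C(C)=C/CO[Si](C)(C)C(C)(C)C)=C(C)C | intermediate
18 | 3-{(3E)-5-[(tert-butyldimethylsilyl)oxy]-3-methylpent-3-en-1-yl}-4-methylpenta-1,3-dien-2-yl trifluoromethanesulfonate | C=C(OS(=O)(=O)C(F)(F)F)C(CC/C(C)=C/CO[Si](C)(C)C(C)(C)C)=C(C)C | intermediate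
19 | methyl (2S,3E)-2-[3-(9-borabicyclo[3.3.1]nonan-9-yl)propyl]-2-methyl-4-(phenylsulfonyl)but-3-enoate (not isolated) | O=S(=O)(c1ccccc1)/C=C/[C@@](C)(C(=O)OC)CCCB1C2CCCC1CCC2 | intermediate
20 | methyl (2S,3E)-2-methyl-2-{6-methyl-4-methylidene-5-[(3E)-5-(tert-butyldimethylsilyloxy)-3-methylpent-3-en-1-yl]hept-5-en-1-yl}-4-(phenylsulfonyl)but-3-enoate | C=C(CCC[C@](C)(C(=O)OC)/C=C/S(=O)(=O)c1ccccc1)C(CC/C(C)=C/CO[Si](C)(C)C(C)(C)C)=C(C)C | intermediate
21 | methyl (2S,3E)-2-methyl-2-{(4E)-4,6-dimethyl-5-[(3E)-5-(tert-butyldimethylsilyloxy)-3-methylpent-3-en-1-yl]hepta-4,6-dien-1-yl}-4-(phenylsulfonyl)but-3-enoate (not isolated) | C=C(C)/C(CC/C(C)=C/CO[Si](C)(C)C(C)(C)C)=C(\C)CCC[C@](C)(C(=O)OC)/C=C/S(=O)(=O)c1ccccc1 | intermediate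
22 | methyl (4S,5R,6S,10S,13E)-15-[(tert-butyldimethylsilyl)oxy]-6-(phenylsulfonyl)labda-8,13-dien-19-oate | CC(C)(C)[Si](C)(C)OC/C=C(\C)CCC1=C(C)C[C@H](S(=O)(=O)c2ccccc2)[C@H]2[C@@](C)(C(=O)OC)CCC[C@]12C | intermediate
23 | methyl (4S,5R,10S,13E)-15-[(tert-butyldimethylsilyl)oxy]labda-8,13-dien-19-oate | CC(C)(C)[Si](C)(C)OC/C=C(\C)CCC1=C(C)CC[C@H]2[C@@](C)(C(=O)OC)CCC[C@]12C | intermediate
24 | (4S,5R,10S,13E)-15-[(tert-butyldimethylsilyl)oxy]labda-8,13-dien-19-oic acid | CC(C)(C)[Si](C)(C)OC/C=C(\C)CCC1=C(C)CC[C@H]2[C@@](C)(C(=O)O)CCC[C@]12C | intermediate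
25 | (4S,5R,10S,13E)-15-hydroxylabda-8,13-dien-19-oic acid | OC/C=C(\C)CCC1=C(C)CC[C@H]2[C@@](C)(C(=O)O)CCC[C@]12C | intermediate
26 | (4S,5R,10S,13E)-15-acetoxylabda-8,13-dien-19-oic acid | CC(=O)OC/C=C(\C)CCC1=C(C)CC[C@H]2[C@@](C)(C(=O)O)CCC[C@]12C | target

Total step count: 15.
Longest linear sequence: 10 steps (steps 6, 7, 8, 9, 10, 11, 12, 13, 14, 15 from 12; the branch 1, 2, 3, 4 joins at step 10 and is equally long).

Steps most likely to fail

Step 11. The hydrogen shift and the cycloaddition share one temperature and cannot be tuned separately. The triene may therefore be drained by a bridged cycloaddition through its 2-substituted diene, or the type 1 addition may discriminate poorly between the tether-exo and tether-endo arrays or between the two dienophile faces. The fallback fixes the diene geometry by synthesis and cyclises below the temperature at which hydrogen shifts set in. It sets out from 14 (through its borane 15) and rejoins the route at 22. Borane 15 would be iodinated (I2, NaOMe) to tert-butyl{[(2E)-5-iodo-3-methylpent-2-en-1-yl]oxy}dimethylsilane F1. C-Alkylation of pentane-2,4-dione (K2CO3, acetone, reflux) would give the 3-substituted pentane-2,4-dione F2. Sulfonylation of its non-chelated enolate (Tf2O, aqueous Me4NOH, toluene) should give the (E)-enol triflate F3, with the triflate trans to the remaining acetyl group. B-alkyl Suzuki–Miyaura coupling of F3 with borane 19 (PdCl2(dppf), K3PO4), which proceeds with retention, would give the tetrasubstituted enone F4. Ketone-selective methylenation (Zn, CH2Br2, TiCl4, THF–CH2Cl2) would then deliver 21 as an isolated compound, to be cyclised to 22 at 140–150 °C in toluene.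

Step 2. The catalyst may differentiate the two enantiotopic ester groups insufficiently, since the methyl and allyl flanks are similar in size, or the reduction may run on to the diol. The fallback replaces asymmetric catalysis by resolution. It sets out from 4 and comes back at 6. Non-selective mono-reduction of 4 (LiAlH(Ot-Bu)3, THF, reflux) would give racemic methyl 2-(hydroxymethyl)-2-methylpent-4-enoate F5. Preparative chromatography on a chiral stationary phase would separate it, and the (S)-enantiomer 6 is carried on.

Step 10. The vinyl sulfone may be hydroborated or reduced in competition with the allyl group, or the hindered dienyl triflate may transmetalate slowly so that the borane is lost by protodeboronation. The fallback carries the dienophile carbon C5 through the fragment union as a protected carbinol and builds the vinyl sulfone afterwards. It sets out from 6 and 18 and comes back at 20. Silylation of 6 (TESCl, imidazole) would give methyl (S)-2-methyl-2-[(triethylsilyloxy)methyl]pent-4-enoate F6. Hydroboration with 9-BBN would give its borane F7, and coupling with 18 under the conditions of step 10 would give the triene bis-silyl ether F8. Selective removal of the triethylsilyl group (PPTS, MeOH, 0 °C) would give the alcohol F9. Dess–Martin oxidation would give the aldehyde F10, and the Horner–Wadsworth–Emmons reaction of step 4 would then give 20.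

Further compounds
F1 | step 11 | tert-butyl{[(2E)-5-iodo-3-methylpent-2-en-1-yl]oxy}dimethylsilane | ICC/C(C)=C/CO[Si](C)(C)C(C)(C)C
F2 | step 11 | 3-{(3E)-5-[(tert-butyldimethylsilyl)oxy]-3-methylpent-3-en-1-yl}pentane-2,4-dione | CC(=O)C(CC/C(C)=C/CO[Si](C)(C)C(C)(C)C)C(C)=O
F3 | step 11 | (2E)-3-{(3E)-5-[(tert-butyldimethylsilyl)oxy]-3-methylpent-3-en-1-yl}-4-oxopent-2-en-2-yl trifluoromethanesulfonate | CC(=O)/C(CC/C(C)=C/CO[Si](C)(C)C(C)(C)C)=C(\C)OS(=O)(=O)C(F)(F)F
F4 | step 11 | methyl (2S,3E)-2-{(4E,8E)-5-acetyl-10-[(tert-butyldimethylsilyl)oxy]-4,8-dimethyldeca-4,8-dien-1-yl}-2-methyl-4-(phenylsulfonyl)but-3-enoate | CC(=O)/C(CC/C(C)=C/CO[Si](C)(C)C(C)(C)C)=C(\C)CCC[C@](C)(C(=O)OC)/C=C/S(=O)(=O)c1ccccc1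
F5 | step 2 | racemic methyl 2-(hydroxymethyl)-2-methylpent-4-enoate | OCC(C)(C(=O)OC)CC=C
F6 | step 10 | methyl (S)-2-methyl-2-[(triethylsilyloxy)methyl]pent-4-enoate | CC[Si](CC)(CC)OC[C@@](C)(C(=O)OC)CC=C
F7 | step 10 | methyl (S)-5-(9-borabicyclo[3.3.1]nonan-9-yl)-2-methyl-2-[(triethylsilyloxy)methyl]pentanoate | CC[Si](CC)(CC)OC[C@@](C)(C(=O)OC)CCCB1C2CCCC1CCC2
F8 | step 10 | methyl (S)-2-methyl-2-[(triethylsilyloxy)methyl]-7-methylidene-8-(propan-2-ylidene)-11-methyl-13-(tert-butyldimethylsilyloxy)tridec-11(E)-enoate (C5 triethylsilyl ether analogue of 20) | C=C(CCC[C@](C)(C(=O)OC)CO[Si](CC)(CC)CC)C(CC/C(C)=C/CO[Si](C)(C)C(C)(C)C)=C(C)C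
F9 | step 10 | C5 primary alcohol analogue of 20 (CH2OH in place of the vinyl sulfone) | C=C(CCC[C@](C)(C(=O)OC)CO)C(CC/C(C)=C/CO[Si](C)(C)C(C)(C)C)=C(C)C
F10 | step 10 | C5 aldehyde analogue of 20 (CHO in place of the vinyl sulfone) | C=C(CCC[C@](C)(C(=O)OC)C=O)C(CC/C(C)=C/CO[Si](C)(C)C(C)(C)C)=C(C)C
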